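**Assumptions:** (i) the orthoester carbon created in step 2 forms as a mixture of both configurations, is carried as such and disappears in step 8, so it is left undefined in the SMILES; (ii) the enantiomer of the BINOL catalyst in step 4 is chosen to deliver 7. Six-ring compounds carry the target numbering: C1 (CH–OAc), C2, C3, C4, C5 (=C–CH2), C6 (=CH), C7 (exocyclic CH2); O1/O4 lie on the α face, O2/O3 on the β face.

**Retrosynthetic overview**
1. Target 13 ⇐ 12: the 3‑O‑benzoate/2‑OH pair is unveiled last from a C2/C3 cyclic methyl orthobenzoate (latent benzoate); C1‑OAc and C7‑OBz come from triol 8 by masked and selective acylation.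
2. 8 ⇐ enoate 7 by ester reduction.
3. Key disconnection: 7 ⇐ meso bis‑epoxy cycloheptanone 5 by a desymmetrising semibenzilic (quasi‑Favorskii) 1,2‑shift. This 7→6 ring contraction forms C5–C6 and makes the carbonyl carbon exocyclic C7; E1cB opening of the second epoxide then gives C5=C6 and C1‑OH.
4. 5 ⇐ cross‑conjugated dienone 3 (double anti epoxidation) ⇐ meso diol 2 ⇐ tropone 1 (dihydroxylation of C4=C5).
5. Ring order: the seven‑membered carbocycle is bought; the dioxolane (step 2) and two oxiranes (step 3) are temporary; the cyclohexene is formed only in step 4.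

**Step 1**
Reactants: 1 tropone
Product: 2 cis-4,5-dihydroxycyclohepta-2,6-dien-1-one (meso; 4R,5S)
Conditions: OsO4 (2 mol %), NMO (1.1 equiv), acetone/H2O 4:1, 0 °C → rt
Reagents that add atoms: N-methylmorpholine N-oxide C[N+]1([O-])CCOCC1; water O (both oxygens are delivered through the OsO4 catalyst)
Why: Upjohn dihydroxylation, in which electrophilic OsO4 should take the C4=C5 bond (the only alkene of tropone not conjugated directly to the carbonyl) and add syn to give the meso cis-diol, fixing the cis relationship of the future O2/O3.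

**Step 2**
Reactants: 2 cis-4,5-dihydroxycyclohepta-2,6-dien-1-one
Product: 3 cis-4,5-O-(α-methoxybenzylidene)-4,5-dihydroxycyclohepta-2,6-dien-1-one (cyclic methyl orthobenzoate; meso ring fusion)
Conditions: PhC(OMe)3 (1.5 equiv), CSA (5 mol %), CH2Cl2, rt; Et3N quench
Reagents that add atoms: trimethyl orthobenzoate COC(OC)(OC)c1ccccc1
Why: Acid-catalysed transorthoesterification of a cis-1,2-diol gives the cis-fused 2-methoxy-2-phenyl-1,3-dioxolane, which is stable to the basic and hydridic steps that follow and already carries the benzoyl carbon of the 3-O-benzoate.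

**Step 3**
Reactants: 3 dienone orthoester
Product: 5 meso (2R,3R,4R,5S,6S,7S)-2,3:6,7-diepoxy-4,5-O-(α-methoxybenzylidene)-4,5-dihydroxycycloheptan-1-one (both oxiranes on the face opposite the dioxolane), via mono-epoxy enone 4 (not isolated)
Conditions: t-BuOOH (2.5 equiv, decane), DBU (1.2 equiv), CH2Cl2, 0 °C
Reagents that add atoms: tert-butyl hydroperoxide CC(C)(C)OO
Why: Weitz–Scheffer nucleophilic epoxidation of both enone units, where t-BuOO⁻ adds to each β-carbon anti to the adjacent dioxolane C–O bond, so both oxiranes form trans to the dioxolane and set the future C4 and C1 carbinol configurations relative to O3 and O2.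

**Step 4**
Reactants: 5 meso bis-epoxy ketone
Product: 7 methyl (3R,4S,5R,6S)-3,6-dihydroxy-4,5-O-(α-methoxybenzylidene)-4,5-dihydroxycyclohex-1-ene-1-carboxylate (target numbering: 1-OH and 4-OH free; 1R,2S,3R,4S), via epoxy ester 6 (not isolated)
Conditions: LaLi3(binaphthoxide)3 (10 mol %, using the enantiomer that gives 7), MeOH (5 equiv), THF, −20 → 0 °C; then DBU (1.5 equiv), rt
Reagents that add atoms: methanol CO
Why: Proposed new method: a catalytic enantioselective desymmetrising semibenzilic (quasi-Favorskii) ring contraction, in which La(III) chelates the ketone oxygen and one of the two enantiotopic oxirane oxygens while the lithium binaphthoxide delivers methanol to C=O, so that in the chelated hemiketal alkoxide the ring bond C1–C7 is antiperiplanar to the activated C2–O bond and shifts from C1 to C2 (7→6 contraction, ester at the new C5, alkoxide at C4 with retention), after which base-induced E1cB opening of the remaining β,γ-epoxide gives C5=C6 and C1–OH with retention, the catalyst's choice of oxirane fixing the absolute configuration of all four carbinol centres; the closest known reactions are the alkoxide-induced semibenzilic rearrangement of non-enolisable α-halo and α,β-epoxy ketones and heterobimetallic BINOL-catalysed desymmetrising openings of meso-epoxides.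

**Step 5**
Reactants: 7 diol enoate
Product: 8 (1R,2S,3R,4S)-5-(hydroxymethyl)-2,3-O-(α-methoxybenzylidene)cyclohex-5-ene-1,2,3,4-tetrol (1-OH, 4-OH and 7-OH free)
Conditions: LiAlH4 (2.5 equiv), THF, −20 → 0 °C; Fieser work-up
Reagents that add atoms: none
Why: 1,2-Reduction of the conjugated ester to the primary allylic alcohol by LiAlH4, to which orthoesters are inert; no stereocentre is touched.

**Step 6**
Reactants: 8 triol
Product: 11 (1R,2S,3R,4S)-1-O-acetyl-5-(hydroxymethyl)-2,3-O-(α-methoxybenzylidene)cyclohex-5-ene-1,2,3,4-tetrol, via boronate 9 (not isolated), via boronate acetate 10 (not isolated)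
Conditions: PhB(OH)2 (1.05 equiv), pyridine, 4 Å MS, rt; then Ac2O (1.5 equiv), DMAP (5 mol %), 0 °C; aq. sorbitol/Na2CO3 work-up
Reagents that add atoms: acetic anhydride CC(=O)OC(C)=O; phenylboronic acid OB(O)c1ccccc1 (present in 9 and 10 only, released on work-up)
Why: Transient boronate masking, in which the 4-OH/7-OH 1,3-diol closes a six-membered dioxaborinane so that only 1-OH is free for DMAP-catalysed acetylation, and the boronate is released on aqueous polyol work-up.

**Step 7**
Reactants: 11 1-O-acetate diol
Product: 12 [(3R,4S,5R,6S)-3-acetoxy-6-hydroxy-4,5-O-(α-methoxybenzylidene)-4,5-dihydroxycyclohex-1-en-1-yl]methyl benzoate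
Conditions: BzCl (1.1 equiv), pyridine, CH2Cl2, −40 °C
Reagents that add atoms: benzoyl chloride O=C(Cl)c1ccccc1
Why: Selective acylation of the primary allylic 7-OH over the secondary 4-OH, which is flanked by the substituted alkene carbon and the dioxolane, at low temperature.

**Step 8**
Reactants: 12 orthoester acetate benzoate
Product: 13 [(3R,4S,5R,6S)-3-acetoxy-5-(benzoyloxy)-4,6-dihydroxycyclohex-1-en-1-yl]methyl benzoate (target)
Conditions: AcOH/H2O 4:1, 0 °C → rt
Reagents that add atoms: water O
Why: Mild acid hydrolysis of the cyclic orthoester through the dioxolan-2-ylium ion and hemiorthoester, which collapses to the axial ester and equatorial alcohol (axial-ester rule for cis-diol orthoesters), and since 4-OH sits pseudoaxial to avoid A(1,2) strain with the C5 substituent, O3 is axial and O2 equatorial, giving the 3-O-benzoate and free 2-OH without touching a stereocentre.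

**Compound list**
1 | tropone (cyclohepta-2,4,6-trien-1-one) | O=C1C=CC=CC=C1 | starting material
2 | cis-4,5-dihydroxycyclohepta-2,6-dien-1-one (meso; 4R,5S) | O=C1C=C[C@@H](O)[C@@H](O)C=C1 | intermediate
3 | cis-4,5-O-(α-methoxybenzylidene)-4,5-dihydroxycyclohepta-2,6-dien-1-one (cis-fused 2-methoxy-2-phenyl-1,3-dioxolane; orthoester carbon as epimer mixture) | O=C1C=C[C@H]2OC(OC)(c3ccccc3)O[C@H]2C=C1 | intermediate
4 | 2,3-mono-epoxide of 3, oxirane anti to the dioxolane (racemate; one enantiomer drawn) | O=C1[C@@H]2O[C@@H]2[C@H]3OC(OC)(c4ccccc4)O[C@H]3C=C1 | intermediate (not isolated)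
5 | meso (2R,3R,4R,5S,6S,7S)-2,3:6,7-diepoxy-4,5-O-(α-methoxybenzylidene)-4,5-dihydroxycycloheptan-1-one | O=C1[C@@H]2O[C@@H]2[C@H]3OC(OC)(c4ccccc4)O[C@H]3[C@@H]2O[C@H]12 | intermediate
6 | methyl cyclohexanecarboxylate with CO2Me on C5 (α), 4-OH (α), C1–C6 oxirane (α) and C2/C3 cis-dioxolane (β) | COC(=O)[C@@H]1[C@H](O)[C@@H](O3)[C@@H](OC3(OC)c2ccccc2)[C@@H]2O[C@H]12 | intermediate (not isolated)
7 | methyl (3R,4S,5R,6S)-3,6-dihydroxy-4,5-O-(α-methoxybenzylidene)-4,5-dihydroxycyclohex-1-ene-1-carboxylate | O[C@@H]1C=C(C(=O)OC)[C@H](O)[C@@H](O3)[C@H]1OC3(OC)c1ccccc1 | intermediate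
8 | (1R,2S,3R,4S)-5-(hydroxymethyl)-2,3-O-(α-methoxybenzylidene)cyclohex-5-ene-1,2,3,4-tetrol | O[C@@H]1C=C(CO)[C@H](O)[C@@H](O3)[C@H]1OC3(OC)c1ccccc1 | intermediate
9 | 4,7-O-phenylboronate (six-membered dioxaborinane) of 8 | O[C@@H]1C=C2COB(c3ccccc3)O[C@@H]2[C@@H](O4)[C@H]1OC4(OC)c1ccccc1 | intermediate (not isolated)
10 | 1-O-acetyl-4,7-O-phenylboronate of 8 | CC(=O)O[C@@H]1C=C2COB(c3ccccc3)O[C@@H]2[C@@H](O4)[C@H]1OC4(OC)c1ccccc1 | intermediate (not isolated)
11 | 1-O-acetate of 8 (4-OH and 7-OH free) | CC(=O)O[C@@H]1C=C(CO)[C@H](O)[C@@H](O3)[C@H]1OC3(OC)c1ccccc1 | intermediate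
12 | 1-O-acetyl-7-O-benzoyl derivative of 8 (4-OH free; C2/C3 orthoester) | CC(=O)O[C@@H]1C=C(COC(=O)c2ccccc2)[C@H](O)[C@@H](O3)[C@H]1OC3(OC)c1ccccc1 | intermediate
13 | [(3R,4S,5R,6S)-3-acetoxy-5-(benzoyloxy)-4,6-dihydroxycyclohex-1-en-1-yl]methyl benzoate | CC(=O)O[C@@H]1C=C(COC(=O)c2ccccc2)[C@H](O)[C@@H](OC(=O)c2ccccc2)[C@H]1O | target

**Totals:** 8 steps; longest linear sequence 8 steps.

**Steps most likely to fail and their fallbacks**

Step 4 (proposed desymmetrising ring contraction; the shift or the enantioselectivity may fail). The fallback sets out from 5 and comes back at 7. Stoichiometric NaOMe in MeOH at 0 °C runs the classical alkoxide semibenzilic contraction and E1cB opening without a chiral catalyst. This gives the racemate, that is 7 together with the enantiomeric diol ester F1. Kinetic resolution with lipase PS and vinyl acetate in MTBE acetylates the (1R)-carbinol (bulky sp3 C2 side, medium vinylic C6 side) to the 1-O-acetyl diol ester F2 and leaves F1 behind. After chromatography, K2CO3 in MeOH converts F2 into 7.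

Step 8 (regiochemistry of orthoester opening; the 2-O-benzoate forms if the ring prefers the conformer with O3 equatorial). The fallback sets out from 12 and comes back at 13. PPTS (cat.) in anhydrous MeOH with HC(OMe)3 as water scavenger exchanges the cyclic orthoester and frees the 1-O-acetyl-7-O-benzoyl 2,3,4-triol F3. Borinic-acid catalysis (2-aminoethyl diphenylborinate 10 mol %, BzCl, i-Pr2NEt, MeCN) then benzoylates the equatorial oxygen of the cis-2,3-diol. That selectivity is complementary to orthoester hydrolysis, so in the conformer that defeats step 8 it places the benzoate on O3 and gives 13.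

Step 1 (site selectivity or sluggish osmylation of tropone). The fallback sets out from 1 and comes back at 3.
- LiAlH4 in Et2O at 0 °C with mild acidic work-up gives cyclohepta-3,5-dien-1-one F4.
- Et3N in CH2Cl2 isomerises it to the conjugated cyclohepta-2,4-dien-1-one F5.
- OsO4/NMO dihydroxylates the distal γ,δ-alkene to racemic cis-4,5-dihydroxycyclohept-2-en-1-one F6.
- PhC(OMe)3/CSA gives the cyclic orthobenzoate enone F7.
- IBX·4-methoxypyridine N-oxide in DMSO at rt dehydrogenates the saturated α′,β′ positions to the dienone 3.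

**Further compounds**
F1 | step 4 | enantiomer of 7, methyl (3S,4R,5S,6R)-3,6-dihydroxy-4,5-O-(α-methoxybenzylidene)-4,5-dihydroxycyclohex-1-ene-1-carboxylate | O[C@H]1C=C(C(=O)OC)[C@@H](O)[C@H](O3)[C@@H]1OC3(OC)c1ccccc1
F2 | step 4 | 1-O-acetate of 7 (methyl ester, 4-OH free) | CC(=O)O[C@@H]1C=C(C(=O)OC)[C@H](O)[C@@H](O3)[C@H]1OC3(OC)c1ccccc1
F3 | step 8 | [(3R,4R,5R,6S)-3-acetoxy-4,5,6-trihydroxycyclohex-1-en-1-yl]methyl benzoate | CC(=O)O[C@@H]1C=C(COC(=O)c2ccccc2)[C@H](O)[C@@H](O)[C@H]1O
F4 | step 1 | cyclohepta-3,5-dien-1-one | O=C1CC=CC=CC1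
F5 | step 1 | cyclohepta-2,4-dien-1-one | O=C1C=CC=CCC1
F6 | step 1 | cis-4,5-dihydroxycyclohept-2-en-1-one (racemate; one enantiomer drawn) | O=C1C=C[C@@H](O)[C@@H](O)CC1
F7 | step 1 | cis-4,5-O-(α-methoxybenzylidene)-4,5-dihydroxycyclohept-2-en-1-one (racemate; orthoester carbon as epimer mixture) | O=C1C=C[C@H]2OC(OC)(c3ccccc3)O[C@H]2CC1
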